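**Retrosynthetic overview**

1. Target 14 ⇐ tricyclic lactone 13: the 3‑arylhexanoic acid is unmasked by opening the O5–acyl bond of a 4‑propyl‑dihydrocoumarin.
2. 13 ⇐ phenol 11 + (E)‑hex‑2‑enal 12: enantioselective [3+3] annulation through an enoyl azolium (an enoyl‑thioester mimic) makes the C6–C bond, the (R) centre and the δ‑lactone.
3. 11 ⇐ chromanone 6 + prenol 7: O5‑prenylation, then a para‑Claisen/Cope shift that can only deliver the prenyl group to C8.
4. 6 ⇐ symmetric o‑tigloyl resorcinol 4: quinidine‑catalysed oxa‑Michael closure sets C2, and equilibration sets C3 trans.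
5. 4 ⇐ phloroglucinol 1 + tigloyl chloride 2, then para‑O‑methylation. Ring order: pyranone first (step 3), δ‑lactone second (step 6, opened in the same flask).

Assumption: the facial sense of both chiral catalysts on these new substrates is taken from their closest known cases (quinine gives 2R with o‑tigloylphenols, so quinidine is used for 2S; the (5aS,10bR) triazolium is taken to give Re‑face attack at C‑β); both hands are sold, so an inverted outcome is corrected by switching to quinine or to the (5aR,10bS) salt.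

**Route**

Step 1
Reactants: 1 phloroglucinol; 2 tigloyl chloride
Product: 3 (E)-2-methyl-1-(2,4,6-trihydroxyphenyl)but-2-en-1-one
Conditions: AlCl3 (4 equiv), PhNO2/CH2Cl2, 0 °C → rt; cold 1 M HCl
Reagents that add atoms: none
Why: Friedel–Crafts C‑acylation of the threefold‑symmetric, electron‑rich triol can give only one ketone, and the aluminium chelate of the o‑hydroxyaryl ketone ties up the phenol oxygens so that the E‑enone survives uncyclized until the cold acid quench.

Step 2
Reactants: 3
Product: 4 (E)-1-(2,6-dihydroxy-4-methoxyphenyl)-2-methylbut-2-en-1-one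
Conditions: TMSCHN2 (1.0 equiv), PhMe/MeOH 4:1, −10 → 0 °C
Reagents that add atoms: trimethylsilyldiazomethane, C[Si](C)(C)C=[N+]=[N-]
Why: Base‑free diazoalkane O‑methylation tracks acidity, so the non‑chelated 4‑OH (a vinylogous carboxylic acid) is methylated ahead of the two carbonyl‑chelated ortho hydroxyls, and without base the tigloyl ketone cannot undergo a premature racemic oxa‑Michael closure.

Step 3
Reactants: 4
Product: 6 (2S,3S)-5-hydroxy-7-methoxy-2,3-dimethylchroman-4-one, via cis-chromanone 5 (not isolated)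
Conditions: quinidine (30 mol%), PhCl, rt, dark; then MgI2·OEt2 (30 mol%), THF, 40 °C
Reagents that add atoms: none
Why: Biomimetic intramolecular oxa‑Michael addition under cinchona base/hydrogen‑bond catalysis: the two ortho hydroxyls of 4 are equivalent so only one chromanone can form, quinidine directs the phenol oxygen to the Si face of C‑β to set C2 as S, kinetic protonation gives mainly the cis isomer 5, and magnesium‑chelate‑assisted enolization then epimerizes C3 alone to the diequatorial trans 2S,3S isomer without opening the ring.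

Step 4
Reactants: 6; 7 prenol (3-methylbut-2-en-1-ol)
Product: 8 (2S,3S)-7-methoxy-2,3-dimethyl-5-[(3-methylbut-2-en-1-yl)oxy]chroman-4-one
Conditions: PPh3, DIAD, THF, 0 °C → rt
Reagents that add atoms: none
Why: Mitsunobu etherification alkylates the chelated 5‑OH by SN2 at the primary carbon of prenol under neutral conditions, leaving C2 and the enolizable C3 untouched.

Step 5
Reactants: 8
Product: 11 (2S,3S)-5-hydroxy-7-methoxy-2,3-dimethyl-8-(3-methylbut-2-en-1-yl)chroman-4-one, via ortho-dienone 9 (not isolated), via para-dienone 10 (not isolated)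
Conditions: Eu(fod)3 (10 mol%), CHCl3, 60 °C
Reagents that add atoms: none
Why: Europium(III)‑catalysed domino aromatic Claisen/Cope (para‑Claisen) rearrangement: a [3,3] shift to C6 gives dienone 9 carrying a reversed prenyl group, a second [3,3] shift passes it to C8 as a normal prenyl group in 10, and enolization gives 11, C8 being the only position para to O5 so that the regiochemistry is fixed by the mechanism.

Step 6
Reactants: 11; 12 (E)-hex-2-enal
Product: 14 (3R)-3-[(2S,3S)-5-hydroxy-7-methoxy-2,3-dimethyl-8-(3-methylbut-2-en-1-yl)-4-oxochroman-6-yl]hexanoic acid (CNP0233409.1), via tricyclic lactone 13 (not isolated)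
Conditions: 12 (1.5 equiv), (5aS,10bR)-N-mesityl aminoindanol-derived triazolium BF4 (15 mol%), i-Pr2NEt (30 mol%), 3,3',5,5'-tetra-tert-butyldiphenoquinone (1.1 equiv), 4 Å MS, PhMe, rt; then THF/H2O, LiOH (5 equiv), 0 °C; 1 M HCl to pH 3, 0 °C
Reagents that add atoms: lithium hydroxide, [Li+].[OH-]
Why: Proposed new method: oxidation of the carbene–enal adduct gives an (E)‑enoyl azolium that stands in for the hex‑2‑enoyl thioester of the biosynthesis, the single free hydroxyl (O5) adds reversibly to its acyl carbon and the single free ring carbon (C6) is delivered to the Re face of C‑β in a Coates–Claisen‑type [3,3] shift (or direct Friedel–Crafts Michael addition) on the face left open by the aminoindanol scaffold, setting the side‑chain centre as R before lactonization frees the carbene, the closest known reaction type being the NHC‑catalysed enantioselective [3+3] annulation of enals or ynals with naphthols, kojic acids and 1,3‑dicarbonyls to 4‑substituted dihydropyranones and dihydrocoumarins; LiOH then cleaves the aryl ester and the 5‑phenoxide so formed damps enolization at C3, so C2 and C3 are not scrambled.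

**Compound list**

1 | phloroglucinol (benzene-1,3,5-triol) | Oc1cc(O)cc(O)c1 | starting material
2 | tigloyl chloride ((E)-2-methylbut-2-enoyl chloride) | C/C=C(\C)C(Cl)=O | starting material
3 | (E)-2-methyl-1-(2,4,6-trihydroxyphenyl)but-2-en-1-one | C/C=C(\C)C(=O)c1c(O)cc(O)cc1O | intermediate
4 | (E)-1-(2,6-dihydroxy-4-methoxyphenyl)-2-methylbut-2-en-1-one | C/C=C(\C)C(=O)c1c(O)cc(OC)cc1O | intermediate
5 | (2S,3R)-5-hydroxy-7-methoxy-2,3-dimethylchroman-4-one (cis) | COc1cc(O)c2c(c1)O[C@@H](C)[C@@H](C)C2=O | intermediate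
6 | (2S,3S)-5-hydroxy-7-methoxy-2,3-dimethylchroman-4-one (trans) | COc1cc(O)c2c(c1)O[C@@H](C)[C@H](C)C2=O | intermediate
7 | prenol (3-methylbut-2-en-1-ol) | CC(C)=CCO | starting material
8 | (2S,3S)-7-methoxy-2,3-dimethyl-5-[(3-methylbut-2-en-1-yl)oxy]chroman-4-one | COc1cc(OCC=C(C)C)c2c(c1)O[C@@H](C)[C@H](C)C2=O | intermediate
9 | (2S,3S)-7-methoxy-2,3-dimethyl-6-(2-methylbut-3-en-2-yl)-2,3-dihydro-4H-chromene-4,5(6H)-dione (C6 epimers) | COC1=CC2=C(C(=O)C1C(C)(C)C=C)C(=O)[C@@H](C)[C@H](C)O2 | intermediate
10 | (2S,3S)-7-methoxy-2,3-dimethyl-8-(3-methylbut-2-en-1-yl)-2,3-dihydro-4H-chromene-4,5(8H)-dione (C8 epimers) | COC1=CC(=O)C2=C(O[C@@H](C)[C@H](C)C2=O)C1CC=C(C)C | intermediate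
11 | (2S,3S)-5-hydroxy-7-methoxy-2,3-dimethyl-8-(3-methylbut-2-en-1-yl)chroman-4-one | COc1cc(O)c2c(c1CC=C(C)C)O[C@@H](C)[C@H](C)C2=O | intermediate
12 | (E)-hex-2-enal | CCC/C=C/C=O | starting material
13 | (4R,8S,9S)-5-methoxy-8,9-dimethyl-6-(3-methylbut-2-en-1-yl)-4-propyl-3,4,8,9-tetrahydro-2H,10H-pyrano[2,3-f]chromene-2,10-dione | CCC[C@@H]1CC(=O)Oc2c1c(OC)c(CC=C(C)C)c1c2C(=O)[C@@H](C)[C@H](C)O1 | intermediate
14 | (3R)-3-[(2S,3S)-5-hydroxy-7-methoxy-2,3-dimethyl-8-(3-methylbut-2-en-1-yl)-4-oxochroman-6-yl]hexanoic acid | CCC[C@H](CC(=O)O)c1c(O)c2c(c(CC=C(C)C)c1OC)O[C@@H](C)[C@H](C)C2=O | target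

**Totals and risks**

Total step count: 6. Longest linear sequence: 6 (1 → 3 → 4 → 6 → 8 → 11 → 14).

Most likely to fail, in order:

Step 6. The annulation is asked of a hindered, carbonyl‑chelated phenol and may stall at O‑acylation or give low ee. The fallback reverses the polarity of the new C6–C bond and sets out from 11. Condensation of 11 with butanal and sodium p‑toluenesulfinate in aqueous formic acid gives the benzylic sulfone (2S,3S)-5-hydroxy-7-methoxy-2,3-dimethyl-8-(3-methylbut-2-en-1-yl)-6-[1-(4-methylbenzenesulfonyl)butyl]chroman-4-one F1. Aqueous NaHCO3 with a cinchona‑derived bifunctional squaramide (10 mol%) in CH2Cl2 expels sulfinate to give the ortho‑quinone methide (2S,3S)-6-butylidene-7-methoxy-2,3-dimethyl-8-(3-methylbut-2-en-1-yl)-2,3-dihydro-4H-chromene-4,5(6H)-dione F2. This takes up Meldrum's acid on the catalyst‑controlled face to give the adduct 5-{(1R)-1-[(2S,3S)-5-hydroxy-7-methoxy-2,3-dimethyl-8-(3-methylbut-2-en-1-yl)-4-oxochroman-6-yl]butyl}-2,2-dimethyl-1,3-dioxane-4,6-dione F3. Warming in toluene closes the lactone onto O5 with loss of acetone and CO2, and the route is rejoined at 13, which is opened with LiOH as in the second half of step 6.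

Step 3. The ee, or the sense of induction, may be poor on this substrate, or C2 may erode during the cis‑to‑trans equilibration. The fallback replaces asymmetric catalysis by resolution with recycling and sets out from 4. K2CO3 in refluxing 2‑butanone closes the ring without stereocontrol to the racemic trans chromanone, that is 6 together with its mirror image (2R,3R)-5-hydroxy-7-methoxy-2,3-dimethylchroman-4-one F4. Preparative chiral SFC separates the two, F4 is returned to the K2CO3 equilibration (retro‑oxa‑Michael and re‑closure racemize it), and the route is rejoined at 6.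

Step 2. Mono‑methylation of the open triol may over‑methylate or pick an ortho hydroxyl. The fallback moves the methylation behind the ring closure, where chelation rather than acidity alone decides, and sets out from 3. Quinidine in PhCl cyclizes 3 to (2S,3R)-5,7-dihydroxy-2,3-dimethylchroman-4-one F5, and MgI2 equilibrates it to (2S,3S)-5,7-dihydroxy-2,3-dimethylchroman-4-one F6. TMSCHN2 (1 equiv, PhMe/MeOH) then methylates only the free 7‑OH, the 5‑OH being locked to the ketone, and the route is rejoined at 6.

**Further compounds**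

F1 | step 6 | (2S,3S)-5-hydroxy-7-methoxy-2,3-dimethyl-8-(3-methylbut-2-en-1-yl)-6-[1-(4-methylbenzenesulfonyl)butyl]chroman-4-one | CCCC(c1c(O)c2c(c(CC=C(C)C)c1OC)O[C@@H](C)[C@H](C)C2=O)S(=O)(=O)c1ccc(C)cc1
F2 | step 6 | (2S,3S)-6-butylidene-7-methoxy-2,3-dimethyl-8-(3-methylbut-2-en-1-yl)-2,3-dihydro-4H-chromene-4,5(6H)-dione | CCCC=C1C(=O)C2=C(O[C@@H](C)[C@H](C)C2=O)C(CC=C(C)C)=C1OC
F3 | step 6 | 5-{(1R)-1-[(2S,3S)-5-hydroxy-7-methoxy-2,3-dimethyl-8-(3-methylbut-2-en-1-yl)-4-oxochroman-6-yl]butyl}-2,2-dimethyl-1,3-dioxane-4,6-dione | CCC[C@H](C1C(=O)OC(C)(C)OC1=O)c1c(O)c2c(c(CC=C(C)C)c1OC)O[C@@H](C)[C@H](C)C2=O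
F4 | step 3 | (2R,3R)-5-hydroxy-7-methoxy-2,3-dimethylchroman-4-one | COc1cc(O)c2c(c1)O[C@H](C)[C@@H](C)C2=O
F5 | step 2 | (2S,3R)-5,7-dihydroxy-2,3-dimethylchroman-4-one | Oc1cc(O)c2c(c1)O[C@@H](C)[C@@H](C)C2=O
F6 | step 2 | (2S,3S)-5,7-dihydroxy-2,3-dimethylchroman-4-one | Oc1cc(O)c2c(c1)O[C@@H](C)[C@H](C)C2=O
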